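**Retrosynthetic overview**
1. The flavanone C-ring opens by retro-oxa-Michael to a 2'-hydroxychalcone. Its C2 stereocentre is set in the last step. The chalcone comes from Claisen–Schmidt condensation of the lavandulyl-type acetophenone with 2,4-dihydroxybenzaldehyde.
2. The aryl–CH2 bond of the acetophenone is formed photochemically. A primary radical from a redox-active ester is joined to the C3' position of commercial 2',4'-dihydroxy-6'-methoxyacetophenone.
3. The redox-active ester comes from (R)-limonene oxide. Periodate cleavage of the ring, Pinnick oxidation and MeMgBr addition give the hydroxy acid. The ring C4 becomes the chain stereocentre (R), so nothing is resolved.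
4. Ring order: the limonene ring is opened first, then the A-ring is alkylated, and the pyranone C-ring is closed last.

**Assumptions**
- 2',4'-Dihydroxy-6'-methoxyacetophenone is commercially available (otherwise it is one Hoesch step from 3,5-dihydroxyanisole).
- C3' (between the two OH groups) is the preferred alkylation site over C5'.
- The flavanone C2 epimers interconvert through the chalcone under mild base.

**Step 1**
Reactants: **1** (R)-limonene 1,2-oxide (commercial cis/trans mixture)
Product: **2** (R)-3-isopropenyl-6-oxoheptanal
Conditions: H5IO6, THF/Et2O, 0 °C → rt, 2 h
Reagents that add atoms: water, O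
Why: Acid-promoted epoxide hydrolysis to the diol is followed by Malaprade periodate cleavage, which opens the ring and leaves the isopropenyl group intact. The stereocentre is β to the aldehyde, so it cannot epimerise and stays R. Both epoxide diastereomers give the same keto-aldehyde.

**Step 2**
Reactants: **2**
Product: **3** (R)-limononic acid, (R)-3-isopropenyl-6-oxoheptanoic acid
Conditions: NaClO2, NaH2PO4, 2-methyl-2-butene, t-BuOH/H2O, rt, 2 h
Reagents that add atoms: sodium chlorite, [Na+].[O-]Cl=O
Why: Pinnick oxidation is chemoselective for the aldehyde. The alkene scavenger protects the isopropenyl group, the ketone is untouched, and the stereocentre is not involved.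

**Step 3**
Reactants: **3**
Product: **4** (R)-6-hydroxy-6-methyl-3-(prop-1-en-2-yl)heptanoic acid
Conditions: MeMgBr (3.5 equiv), CeCl3 (anhydrous), THF, −78 → 0 °C; then aq. citric acid workup
Reagents that add atoms: methylmagnesium bromide, C[Mg]Br
Why: The first equivalent of Grignard deprotonates the acid to the carboxylate, which is inert to further addition at low temperature. The cerium-moderated Grignard then adds to the methyl ketone to give the tertiary carbinol with little enolisation. The stereocentre is not involved.

**Step 4**
Reactants: **4**
Product: **5** 1,3-dioxoisoindolin-2-yl (R)-6-hydroxy-6-methyl-3-(prop-1-en-2-yl)heptanoate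
Conditions: N-hydroxyphthalimide, DIC, DMAP (cat.), CH2Cl2, rt, 3 h
Reagents that add atoms: N-hydroxyphthalimide, O=C1c2ccccc2C(=O)N1O
Why: Carbodiimide esterification. The acidic N–OH is far more reactive toward the O-acylisourea than the hindered tertiary alcohol, and 7-ring lactonisation is unfavourable, so the acid is converted selectively into the redox-active ester. The stereocentre is untouched.

**Step 5**
Reactants: **5**; **6** 2',4'-dihydroxy-6'-methoxyacetophenone (2.5 equiv)
Product: **7** 1-[2,4-dihydroxy-3-((R)-5-hydroxy-5-methyl-2-(prop-1-en-2-yl)hexyl)-6-methoxyphenyl]ethan-1-one
Conditions: Cs2CO3 (2 equiv), DMSO (0.1 M), blue LEDs (456 nm), no photocatalyst, N2, rt, 16 h; then aq. citric acid (pH 4) workup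
Reagents that add atoms: none
Why: Proposed new method: the 4'-phenolate of **6** is the electron donor in a visible-light electron-donor–acceptor complex with the N-hydroxyphthalimide (NHPI) ester. Single-electron transfer and loss of phthalimide anion and CO2 give a phenoxyl radical and a primary alkyl radical. The alkyl radical couples with the phenoxyl radical, or adds to a second phenolate and the resulting radical anion reduces another ester to propagate a chain. Bond formation is at C3', which is ortho to both oxygens (the 6'-OMe hinders C5'), and tautomerisation rearomatises the ring. The closest known chemistry is EDA-complex decarboxylative radical alkylation with NHPI esters, and ortho-C–H alkylation of phenolates and naphtholates with radicals. What is new is the use of an unactivated, β-branched homoallylic primary radical on an acyl-resorcinolate, with no metal or photocatalyst. The excess phenolate (about 0.25 M) should trap the radical faster than the 3-exo vinyl shift, so the (R) centre is retained. The reaction is a C–H alkylation with no new stereocentre.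

**Step 6**
Reactants: **7**; **8** 2,4-dihydroxybenzaldehyde
Product: **9** (E)-1-[2,4-dihydroxy-3-((R)-5-hydroxy-5-methyl-2-(prop-1-en-2-yl)hexyl)-6-methoxyphenyl]-3-(2,4-dihydroxyphenyl)prop-2-en-1-one
Conditions: KOH (aq., ≥8 equiv), EtOH, 50 °C, 48 h; then 1 M citric acid to pH 3–4
Reagents that add atoms: none
Why: Claisen–Schmidt aldol condensation gives the E-enone, as in standard polyhydroxychalcone syntheses, with excess base to cover the phenolic OH groups. The tertiary alcohol and isopropenyl group are inert to base. Any flavanone formed in situ converges with the chalcone in step 7, and no stereocentre is touched.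

**Step 7**
Reactants: **9**
Products: **10** (2S)-flavanone bearing the (2'R) chain (target), and **11** its C2 epimer
Conditions: NaOAc, EtOH, reflux, 24 h; then preparative reversed-phase HPLC to separate **10** from **11**. Resubject **11** to the same conditions.
Reagents that add atoms: none
Why: Intramolecular oxa-Michael cyclisation of the 2'-OH onto the enone (chalcone → flavanone) closes the C-ring. The remote (R) centre does not control C2, so **10** and **11** form as roughly 1:1 diastereomers. They are separated by ordinary chromatography, since they are diastereomers. **11** is recycled through retro-oxa-Michael ring opening to **9** and reclosure, so repeated cycles convert the material to **10**. No protecting groups were used, so no deprotection is needed.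

**Compound list**
1 | (R)-limonene 1,2-oxide (cis/trans) | CC12CC[C@H](CC1O2)C(C)=C | starting material
2 | (R)-3-isopropenyl-6-oxoheptanal | C=C(C)[C@@H](CC=O)CCC(C)=O | intermediate
3 | (R)-limononic acid | C=C(C)[C@@H](CC(=O)O)CCC(C)=O | intermediate
4 | (R)-6-hydroxy-6-methyl-3-(prop-1-en-2-yl)heptanoic acid | C=C(C)[C@@H](CC(=O)O)CCC(C)(C)O | intermediate
5 | NHPI ester of 4 | C=C(C)[C@@H](CC(=O)ON1C(=O)c2ccccc2C1=O)CCC(C)(C)O | intermediate
6 | 2',4'-dihydroxy-6'-methoxyacetophenone | CC(=O)c1c(O)cc(O)cc1OC | starting material
7 | 3'-alkylated acetophenone | CC(=O)c1c(OC)cc(O)c(C[C@H](C(C)=C)CCC(C)(C)O)c1O | intermediate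
8 | 2,4-dihydroxybenzaldehyde | O=Cc1ccc(O)cc1O | starting material
9 | (E)-chalcone | O=C(/C=C/c1ccc(O)cc1O)c1c(OC)cc(O)c(C[C@H](C(C)=C)CCC(C)(C)O)c1O | intermediate
10 | (2S)-2-(2,4-dihydroxyphenyl)-7-hydroxy-5-methoxy-8-[(2R)-5-hydroxy-5-methyl-2-(prop-1-en-2-yl)hexyl]chroman-4-one | C=C(C)[C@H](CCC(C)(C)O)Cc1c(O)cc(OC)c2c1O[C@H](c1ccc(O)cc1O)CC2=O | target
11 | (2R)-C2 epimer of 10 | C=C(C)[C@H](CCC(C)(C)O)Cc1c(O)cc(OC)c2c1O[C@@H](c1ccc(O)cc1O)CC2=O | intermediate (recycled to 9 and on to 10)

**Total steps:** 7. **Longest linear sequence:** 7 (1 → 2 → 3 → 4 → 5 → 7 → 9 → 10).

**Three steps most likely to fail**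
1. **Step 5 (proposed new step).**
   - Risks: the phenolate may O-acylate with the active ester, C3'/C5' selectivity may be poor, and the homoallylic radical may undergo the 3-exo vinyl shift.
   - Fallback (known chemistry): brominate **6** with NBS and separate the 3'-bromide. Couple it with **5** by Ni-catalysed reductive decarboxylative arylation (NiI2/bipyridine-type ligand, Zn, DMA). The rest of the route is unchanged.
2. **Step 7 (epimer separation).**
   - Risks: the two epimers differ only by a remote stereocentre, so they may co-elute, and the yield per pass is capped near 50%.
   - Fallback: peracetylate the phenols of the epimer mixture (the tertiary alcohol stays free) and separate the diastereomeric acetates by silica chromatography or crystallisation. Remove the acetates with hydrazinium acetate in DMF. Any epimerisation returns material to the equilibrium pool.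
3. **Step 6 (unprotected polyphenol condensation).**
   - Risks: polyphenolate formation can stall the aldol or give low yields.
   - Fallback: use the 2,4-bis-MOM ether of **8** and the 4'-OMOM derivative of **7**. Run the condensation and cyclisation, then remove the MOM groups with ZnBr2/PrSH.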